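## Structural features

The target (C25H30O4) is a benzophenone: a hexasubstituted ring A is joined through a ketone carbonyl to an unsubstituted phenyl ring B. Numbered along the SMILES string, ring A carries methoxy at C1, a prenyl (3-methylbut-2-enyl) group at C2, a free hydroxyl at C3, the benzoyl group at C4, methoxy at C5 and the second prenyl group at C6. This is an acylphloroglucinol whose two remaining ring carbons are both C-prenylated. There is no stereocentre, so no stereocentres stand next to each other, and each alkene ends in two identical methyl groups, so there is no alkene geometry. The fragile parts are the prenyl group next to the C3 hydroxyl (acid closes it to a chroman), the electron-rich ring (easily oxidised) and the reducible diaryl ketone. The real difficulty is regiochemical: all six ring positions must be filled correctly, one of three phloroglucinol oxygens must stay unmethylated, and both prenyl groups must be attached through carbon in the normal sense, without O-alkylation or over-alkylation. The key step uses the bond between the benzylic CH2 (on C2 and on C6) and the vinylic CH of each prenyl group, both ends of which can be halides. Ring A then only needs a CH2Cl handle at C2 and at C6, the two positions the acylphloroglucinol core leaves open.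

## Logic of the disconnections

**14 to 13.** The acetyl–oxygen bond on the C3 oxygen is cut. A free hydroxyl ortho and para to benzylic chlorides would expel chloride and give quinone methides, so the hydroxyl stays masked until the last step. Nothing is gained in skeleton. The forward step must cleave an aryl ester without acid, so that the C3 hydroxyl does not add to the C2 prenyl alkene.

**13 to 9 and two molecules of 10.** The CH2–CH bond of each prenyl group is cut. The cut lies one carbon away from the crowded ring, both fragments are electrophiles, and there is no C-versus-O or normal-versus-reverse question. Eight carbons and both alkenes are removed. The forward step must couple twice on one molecule, beat benzyl homocoupling, and leave the ketone and the acetate untouched. 9 keeps the acetate because it blocks quinone methide formation, weakens the donor push on the benzylic chlorides, and comes off in one mild step.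

**9 to 5 and 6.** The ring-to-CH2 bonds at C2 and C6 are cut. These are the only open positions of ring A, each ortho or para to both methoxy groups and meta to the acyl group, so electrophilic substitution has no regiochemical choice. Each one-carbon unit and its chlorine come from 6, which carries them as a non-volatile α-chloro ether. The acetate is installed before this step, not after it. The forward step must substitute twice without diarylmethane condensation and without losing the acetate.

**5 to 4.** The acetyl–oxygen bond is cut. The only demand is acylation of a hydrogen-bonded, flanked phenol.

**4 to 1 and 2, through 3.** The C4–carbonyl bond and the O–CH3 bond at the C3 oxygen are cut. The threefold symmetry of 1 makes every ring position the same, and the new ketone singles out one ortho methoxy group by chelation. This reaches two commodity chemicals. The forward step must acylate once and cleave exactly one ether.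

## Other disconnections considered

**Alternative 1:** Danheiser benzannulation.
- **Cut:** ring A is opened at C2–C3, C3–C4 and C1–C6. This leads to the diazo ketone A1 (with the C6 prenyl group, the C5 methoxy group and the future benzylic carbon as a racemic silyl ether) and the ynol ether A2 (C1 with its methoxy group, C2 with its prenyl group).
- **Forward step:** irradiation of A1 would trigger a Wolff rearrangement. The ketene unit would add (2+2) across the triple bond of A2, its carbonyl carbon bonding to the prenyl-bearing alkyne carbon. Four-electron opening of the four-membered ring, six-electron closure of C3 to C4 and tautomerisation would give the phenol A3.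
- **In favour:** every substituent position follows from the connectivity and polarity of two acyclic pieces. The C3 hydroxyl emerges free and distinct from the two methoxy oxygens, with no selective ether cleavage.
- **Against:** A1 is a densely functionalised α-diazo enone that needs a multistep preparation ending in diazo transfer, and A2 must also be made. Photolysis of a diazo compound with two alkenes invites carbene side reactions. The benzylic carbon arrives at the alcohol oxidation level, so a stereocentre is made only to be erased. Two operations follow the key step (desilylation, then oxidation of an ortho-hydroxy benzhydrol on an oxidisable ring), against one in the chosen plan.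
- **Comparison:** on structure the alternative is the better plan in one respect, since it does not rely on the directing effects of ring A. That reliance costs little here, because 1 is symmetric and 5 has only two open positions. On mechanism it is also better in one respect: the pericyclic cascade needs no metal and meets no reducible ketone. On step economy the chosen plan (five steps from four purchasable compounds) should be much shorter; A1 alone would need about as many steps.

**Alternative 2:** biomimetic Claisen cyclisation.
- **Cut:** the ring bond between C4 and an oxygenated neighbour (C4–C5 in the numbering of 14) is opened, giving the open-chain triketo ester A4.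
- **Forward step:** Mg(OMe)2 would deprotonate the methylene between the phenyl ketone and the next ketone. The chelated enolate carbon would attack the terminal ester (Claisen condensation, six-membered closure), and enolisation would give the triol A5. Two of its three hydroxyls would then be methylated to reach 14.
- **In favour:** the closure follows the biosynthesis of acylphloroglucinols and is driven by aromatisation. It needs no protecting group, no halomethylating agent and no electrolysis, so on operational hazard it is the better plan. A5 has a mirror plane, and the hydroxyl that stays chelated to the ketone is the least nucleophilic, so dimethylation should be selective. One step follows the key step, which equals the chosen plan.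
- **Against:** A4 is a 3,5,7-trioxo ester with two α-prenyl branches. It would be a mixture of diastereomers and enol forms, and it could close by aldol reaction or lactonise instead of the wanted C-acylation. Its assembly moves the two C-prenylations onto an acyclic polyketone without making them easier. O-methylation of a 3,5-dialkylated acylphloroglucinol also competes with dearomatising C-methylation.
- **Comparison:** on structure both plans give the same ring, but the alternative leaves the differentiation of the three oxygens to the end, where the chosen plan settles it in step 1. On mechanism an ionic closure under thermodynamic control replaces a catalytic radical–organometallic cycle, which is simpler but offers less control over competing closures. On step economy the chosen plan should be shorter because of the length of the route to A4.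

**Alternative 3:** pyranone to arene.
- **Cut:** C5–C6 and C1–C2 are opened. Ring A divides into a four-carbon unit (C2 to C5) held in the pyranone A6 and a two-carbon unit (C6 and C1), the ynol ether A2 of alternative 1.
- **Forward step:** an inverse-demand (4+2) cycloaddition would join the electron-poor diene of A6 to A2, the prenyl-bearing alkyne carbon bonding to the methoxy-bearing C6 of the pyranone. A decarboxylative retro-(4+2) opening of the lactone bridge would give the silyl ether A7, and fluoride would release 14.
- **In favour:** the ketone is already at the right oxidation level, and the ring is completed with all six substituents in one convergent step. Only one deprotection remains, which equals the chosen plan. No reductant is present, which is an advantage over step 4.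
- **Against:** A6 is a 6-alkoxy-2-pyranone, a cyclic acyl ketene acetal that is sensitive to water and nucleophiles. Its own synthesis is long and has regiochemical problems (C-benzoylation, silylation versus methylation of a tricarbonyl system). Its two oxygen donors make the diene less electron-poor, so heating would probably be needed, and the regiochemistry depends on which end of the diene is more electrophilic.
- **Comparison:** on structure the alternative is better in convergency. On mechanism it is metal-free but rests on a labile diene with uncertain polarisation, while the chosen plan rests on a catalytic coupling whose competing pathways are understood. On step economy the chosen plan should win clearly.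

Key step: step 4

Remark on the chemistry: the phenol is acetylated before the chloromethylation, because a free hydroxyl ortho or para to CH2Cl would lose chloride to a quinone methide.

Remark on the chemistry: 1,4-bis(chloromethoxy)butane 6 is assumed to be a purchasable reagent; it is chosen because it delivers CH2Cl groups from a liquid of low volatility, so no formaldehyde–HCl gas mixture is handled.

Remark on the chemistry: in steps 3 and 4 either benzylic site may react first, so both mono-substituted intermediates are numbered; they converge on one product.

## Route

Step 1
Reactants: 1 1,3,5-trimethoxybenzene; 2 benzoyl chloride
Product: 4 (2-hydroxy-4,6-dimethoxyphenyl)(phenyl)methanone, via 2,4,6-trimethoxybenzophenone 3 (not isolated)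
Conditions: AlCl3 (2.5 equiv), CH2Cl2, 0 °C to 40 °C; then ice, 1 M HCl
Reagents that add atoms: none
Why: Friedel–Crafts acylation of the threefold-symmetric, strongly activated arene can give only 3; AlCl3 held in a six-membered chelate between the carbonyl oxygen and an ortho methoxy oxygen then cleaves that one O–CH3 bond by chloride attack at methyl. The resulting aluminium phenoxide chelate ties up the carbonyl, so the second ortho ether and the para ether should survive.

Step 2
Reactants: 4 (2-hydroxy-4,6-dimethoxyphenyl)(phenyl)methanone
Product: 5 2-benzoyl-3,5-dimethoxyphenyl acetate
Conditions: Ac2O, pyridine, DMAP (cat.), CH2Cl2, rt
Reagents that add atoms: acetic anhydride, CC(=O)OC(C)=O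
Why: DMAP-catalysed acylation through the acylpyridinium ion overcomes the low nucleophilicity of the hydrogen-bonded, flanked phenol. Masking the hydroxyl before any benzylic halide exists prevents quinone methide formation and lowers the donor strength of ring A for step 3.

Step 3
Reactants: 5 2-benzoyl-3,5-dimethoxyphenyl acetate; 6 1,4-bis(chloromethoxy)butane
Product: 9 2-benzoyl-4,6-bis(chloromethyl)-3,5-dimethoxyphenyl acetate, via 4-(chloromethyl) monochloride 7 (not isolated), via 6-(chloromethyl) monochloride 8 (not isolated)
Conditions: 6 (2.5 equiv), SnCl4 (0.2 equiv), CH2Cl2, 0 °C to rt, slow addition of 5; cold aq NaHCO3 wash
Reagents that add atoms: none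
Why: Friedel–Crafts chloromethylation with an α-chloro ether: SnCl4 ionises a C–Cl bond of 6 to an alkoxymethyl cation, ring A attacks it, and the benzylic ether first formed is exchanged for chloride by the chloride and HCl present, as with chloromethyl methyl ether but with a non-volatile reagent. Ring A has only two open positions, each ortho or para to both methoxy groups and meta to the acyl group, and ring B is deactivated, so there is no regiochemical choice. An excess of 6 and slow addition of 5 keep free ring positions scarce, which should suppress diarylmethane condensation, and the anhydrous medium keeps the aryl acetate in place.

Step 4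
Reactants: 9 2-benzoyl-4,6-bis(chloromethyl)-3,5-dimethoxyphenyl acetate; 10 1-bromo-2-methylprop-1-ene
Product: 13 2-benzoyl-3,5-dimethoxy-4,6-bis(3-methylbut-2-enyl)phenyl acetate, via 4-prenyl monochloride 11 (not isolated), via 6-prenyl monochloride 12 (not isolated)
Conditions: 10 (4 equiv), NiBr2(dme) (15 mol%), 2,2'-bipyridine (18 mol%), NaI, DMA, RVC cathode, Zn anode, undivided cell, constant current with the cathode kept at the nickel wave (expected near −1.2 V vs SCE), rt, slow addition of 9
Reagents that add atoms: none
Why: This is a nickel-catalysed reductive cross-electrophile coupling of a benzyl chloride with an alkenyl bromide, driven by the cathode in place of a metal powder, a known reaction type used here twice on one arene. Cathodic reduction of (bpy)NiBr2 gives zerovalent nickel, which inserts into the C(sp2)–Br bond of 10 to give a divalent alkenylnickel bromide, while monovalent nickel abstracts halogen from a CH2Cl group of 9 (or from the iodide formed by exchange with NaI) to give a benzyl radical. The radical is captured by the divalent alkenylnickel species, and reductive elimination from trivalent nickel forms the CH2–CH bond and returns monovalent nickel; the cycle runs once at each benzylic site, through 11 or 12. No ring is closed and no stereocentre is formed, and the uncoupled alkene carbon of 10 carries two methyl groups, so no geometry can be lost. The step needs cross-coupling to win over benzyl homocoupling (oligomers for a bis-electrophile), over hydrodechlorination and over reduction of the diaryl ketone, with the acetate kept. The two halides are activated by different elementary steps (two-electron oxidative addition for the alkenyl bromide, halogen-atom abstraction for the benzyl chloride), and with 10 in excess and 9 added slowly each benzyl radical should meet an alkenylnickel species before a second radical. The cathode is held at the nickel bipyridine wave, well short of the ketone wave, and the carbonyl is further twisted out of conjugation with ring A by its two ortho substituents. The acetate blocks phenoxide-driven loss of chloride, and insertion of nickel into the aryl C–O bond is not expected at room temperature with bipyridine as ligand.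

Step 5
Reactants: 13 2-benzoyl-3,5-dimethoxy-4,6-bis(3-methylbut-2-enyl)phenyl acetate
Product: 14 [2-hydroxy-4,6-dimethoxy-3,5-bis(3-methylbut-2-enyl)phenyl](phenyl)methanone
Conditions: K2CO3 (0.2 equiv), MeOH, 0 °C to rt; aq NH4Cl
Reagents that add atoms: none
Why: Base-catalysed transesterification (methanolysis) of an aryl acetate, with the chelated phenoxide as a good leaving group; the ketone, the methyl ethers and the prenyl alkenes are inert to methoxide at room temperature. The buffered, non-acidic work-up avoids acid-induced cyclisation of the C3 hydroxyl onto the C2 prenyl group.

## Compound list

1 | 1,3,5-trimethoxybenzene | COc1cc(OC)cc(OC)c1 | starting material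
2 | benzoyl chloride | O=C(Cl)c1ccccc1 | starting material
3 | phenyl(2,4,6-trimethoxyphenyl)methanone (2,4,6-trimethoxybenzophenone) | COc1cc(OC)c(C(=O)c2ccccc2)c(OC)c1 | intermediate (not isolated)
4 | (2-hydroxy-4,6-dimethoxyphenyl)(phenyl)methanone | COc1cc(O)c(C(=O)c2ccccc2)c(OC)c1 | intermediate
5 | 2-benzoyl-3,5-dimethoxyphenyl acetate | COc1cc(OC(C)=O)c(C(=O)c2ccccc2)c(OC)c1 | intermediate
6 | 1,4-bis(chloromethoxy)butane | ClCOCCCCOCCl | starting material
7 | 2-benzoyl-4-(chloromethyl)-3,5-dimethoxyphenyl acetate | COc1cc(OC(C)=O)c(C(=O)c2ccccc2)c(OC)c1CCl | intermediate (not isolated)
8 | 2-benzoyl-6-(chloromethyl)-3,5-dimethoxyphenyl acetate | COc1cc(OC)c(C(=O)c2ccccc2)c(OC(C)=O)c1CCl | intermediate (not isolated)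
9 | 2-benzoyl-4,6-bis(chloromethyl)-3,5-dimethoxyphenyl acetate | COc1c(CCl)c(OC(C)=O)c(C(=O)c2ccccc2)c(OC)c1CCl | intermediate
10 | 1-bromo-2-methylprop-1-ene | CC(C)=CBr | starting material
11 | 2-benzoyl-6-(chloromethyl)-3,5-dimethoxy-4-(3-methylbut-2-enyl)phenyl acetate | COc1c(CCl)c(OC(C)=O)c(C(=O)c2ccccc2)c(OC)c1CC=C(C)C | intermediate (not isolated)
12 | 2-benzoyl-4-(chloromethyl)-3,5-dimethoxy-6-(3-methylbut-2-enyl)phenyl acetate | COc1c(CC=C(C)C)c(OC(C)=O)c(C(=O)c2ccccc2)c(OC)c1CCl | intermediate (not isolated)
13 | 2-benzoyl-3,5-dimethoxy-4,6-bis(3-methylbut-2-enyl)phenyl acetate | COc1c(CC=C(C)C)c(OC(C)=O)c(C(=O)c2ccccc2)c(OC)c1CC=C(C)C | intermediate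
14 | [2-hydroxy-4,6-dimethoxy-3,5-bis(3-methylbut-2-enyl)phenyl](phenyl)methanone | COc1c(CC=C(C)C)c(O)c(C(=O)c2ccccc2)c(OC)c1CC=C(C)C | target

## Step count and least certain steps

Total step count: 5. Longest linear sequence: 5 steps (1 to 4 to 5 to 9 to 13 to 14); 2, 6 and 10 are purchased and enter directly.

**Step 4 (key step).**
- The most likely failure is homocoupling of benzyl radicals, which for a substrate with two benzylic chlorides means oligomerisation.
- Hydrodechlorination to methyl groups and stalling after one coupling are also possible.
- The benzylic chlorides sit ortho and para to oxygen donors, so they may ionise and solvolyse in DMA before the catalyst reaches them. For this reason 9 should be used fresh and without chromatography.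
- A cathode potential drifting negative would start ketyl formation at the diaryl ketone.
- Fallback, from 10 and 9, returning at 13: magnesium insertion into 10 (Mg, THF) gives (2-methylprop-1-enyl)magnesium bromide F1. Transmetalation with ZnCl2 gives chloro(2-methylprop-1-enyl)zinc F2. A Negishi coupling of F2 (3 equiv) with 9 under Pd(PPh3)4 in THF at rt to 50 °C forms the same two CH2–CH bonds. This replaces the radical and cathodic steps by oxidative addition of zerovalent palladium into the benzylic C–Cl bond and a polar transmetalation. Alkenylzinc halides add neither to the diaryl ketone nor to the aryl acetate under these conditions.

**Step 3.**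
- The most likely failure is Friedel–Crafts condensation of a newly formed benzylic chloride with a ring that still has a free position (diarylmethane formation), which SnCl4 can promote.
- The second substitution may stall on the ring once it is deactivated by the first CH2Cl group.
- Exchange of the first-formed benzylic ethers for chloride may be incomplete, and the activated benzylic chlorides may hydrolyse or re-etherify during the aqueous wash.
- Lewis-acid cleavage of the acetyl group, followed by quinone methide chemistry, or of the methyl ether chelated to the ketone is possible.
- Although 6 is far less volatile than chloromethyl methyl ether, it is still an alkylating α-chloro ether and is handled in a hood; the aqueous waste is treated with ammonia.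
- Fallback, from 4, returning at 9: a double Mannich reaction of 4 with aqueous formaldehyde and dimethylamine in ethanol at reflux places CH2NMe2 ortho and para to the free hydroxyl, giving [3,5-bis(dimethylaminomethyl)-2-hydroxy-4,6-dimethoxyphenyl](phenyl)methanone F3. O-Acetylation (Ac2O, pyridine, rt) gives 2-benzoyl-4,6-bis(dimethylaminomethyl)-3,5-dimethoxyphenyl acetate F4. Ethyl chloroformate (2.5 equiv, CH2Cl2, 0 °C to rt) then cleaves each benzylic C–N bond through the acylammonium chloride (von Braun-type dealkylation) and gives 9. This sequence uses no α-chloro ether and no Lewis acid.

**Step 1.**
- The most likely failure is loss of control in the ether cleavage: either a second ortho O–CH3 bond is cleaved, or cleavage is incomplete and 3 remains mixed with 4.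
- Fallback, from 2 and purchased 3,5-dimethoxyphenol F5, returning at 4: O-benzoylation of F5 with 2 (Et3N, CH2Cl2) gives 3,5-dimethoxyphenyl benzoate F6. A Fries rearrangement (TiCl4, heat) with chelation-directed ortho migration then gives 4. No ether has to be cleaved in this sequence.

## Further compounds

F1 | step 4 | (2-methylprop-1-enyl)magnesium bromide | CC(C)=C[Mg]Br
F2 | step 4 | chloro(2-methylprop-1-enyl)zinc | CC(C)=C[Zn]Cl
F3 | step 3 | [3,5-bis(dimethylaminomethyl)-2-hydroxy-4,6-dimethoxyphenyl](phenyl)methanone | COc1c(CN(C)C)c(O)c(C(=O)c2ccccc2)c(OC)c1CN(C)C
F4 | step 3 | 2-benzoyl-4,6-bis(dimethylaminomethyl)-3,5-dimethoxyphenyl acetate | COc1c(CN(C)C)c(OC(C)=O)c(C(=O)c2ccccc2)c(OC)c1CN(C)C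
F5 | step 1 | 3,5-dimethoxyphenol | COc1cc(O)cc(OC)c1
F6 | step 1 | 3,5-dimethoxyphenyl benzoate | COc1cc(OC)cc(OC(=O)c2ccccc2)c1
A1 | alternative 1 | racemic (2Z)-1-(tert-butyldimethylsilyloxy)-5-diazo-3-methoxy-8-methyl-1-phenylnona-2,7-dien-4-one | CC(C)=CCC(=[N+]=[N-])C(=O)/C(OC)=C/C(O[Si](C)(C)C(C)(C)C)c1ccccc1
A2 | alternative 1 | 1-methoxy-5-methylhex-4-en-1-yne | COC#CCC=C(C)C
A3 | alternative 1 | racemic 6-[(tert-butyldimethylsilyloxy)(phenyl)methyl]-3,5-dimethoxy-2,4-bis(3-methylbut-2-enyl)phenol | COc1c(CC=C(C)C)c(O)c(C(O[Si](C)(C)C(C)(C)C)c2ccccc2)c(OC)c1CC=C(C)C
A4 | alternative 2 | methyl 2,4-bis(3-methylbut-2-enyl)-3,5,7-trioxo-7-phenylheptanoate (mixture of stereoisomers and enol forms) | COC(=O)C(CC=C(C)C)C(=O)C(CC=C(C)C)C(=O)CC(=O)c1ccccc1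
A5 | alternative 2 | 2,4,6-trihydroxy-3,5-bis(3-methylbut-2-enyl)benzophenone | Oc1c(CC=C(C)C)c(O)c(C(=O)c2ccccc2)c(O)c1CC=C(C)C
A6 | alternative 3 | 5-benzoyl-4-(tert-butyldimethylsilyloxy)-6-methoxy-3-(3-methylbut-2-enyl)pyran-2-one | COC1=C(C(=O)c2ccccc2)C(O[Si](C)(C)C(C)(C)C)=C(CC=C(C)C)C(=O)O1
A7 | alternative 3 | [2-(tert-butyldimethylsilyloxy)-4,6-dimethoxy-3,5-bis(3-methylbut-2-enyl)phenyl](phenyl)methanone | COc1c(CC=C(C)C)c(O[Si](C)(C)C(C)(C)C)c(C(=O)c2ccccc2)c(OC)c1CC=C(C)C
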